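The hydroxyl-bearing carbon C6 of the benzotropolone, flanked by the C5 carbonyl and by C7 (which holds flavan B), is read as a single carbon inserted into the C1=C2 enol ether bond of a six-membered dihydronaphthalene ring; the enol ether oxygen survives as the C5 carbonyl oxygen. One operation, dibromocarbene addition followed by opening of the methoxy dibromocyclopropane with loss of bromomethane, makes C5–C6 and C6–C7 and turns the six-membered ring into the seven-membered 6-bromo enone. Its substrate is a tetrasubstituted 1-methoxy-3,4-dihydronaphthalene that already carries both benzyl-protected cis-flavans, flavan A (O3 silylated) on the benzo ring and flavan B on the enol ether carbon C2.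

Key step: step 19

Remark on locants: dihydronaphthalenes use naphthalene locants (C1 enol ether carbon, C2, C5 site of flavan A, C7/C8 benzyloxy); benzo[7]annulenones use C5 carbonyl, C6, C7 (flavan B), C8, C9, C1 (flavan A), C3/C4 benzyloxy.

Remark on shorthand: "flavan A unit" is (2R,3R)-5,7-bis(benzyloxy)-3-(triisopropylsilyloxy)chroman-2-yl and "flavan B unit" is (2R,3R)-3,5,7-tris(benzyloxy)chroman-2-yl.

Remark on materials: compounds 1, 11, 13 and 35 are assumed to be purchased.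

Remark on design: the ring is dehydrogenated without a quinone oxidant, because the C4 methylene groups of 5,7-dialkoxyflavans are themselves oxidised by such reagents. Flavan A carries a triisopropylsilyl ether, which should resist oxygen-to-oxygen silyl migration during the basic ring closure. The C5 halogen is iodine, so that it can be metalated in the presence of the C2 vinyl bromide.

Step 1
Reactants: 1 4-(3,4-dimethoxyphenyl)butanoic acid
Product: 2 4-(2-bromo-4,5-dimethoxyphenyl)butanoic acid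
Conditions: NBS, MeCN, 0 °C to rt
Reagents that add atoms: N-bromosuccinimide, O=C1CCC(=O)N1Br
Why: Electrophilic aromatic bromination should go para to the C3 methoxy group at the ring position next to the side chain, which blocks the site where acylation would otherwise close.

Step 2
Reactants: 2 4-(2-bromo-4,5-dimethoxyphenyl)butanoic acid
Product: 3 5-bromo-7,8-dimethoxy-3,4-dihydronaphthalen-1(2H)-one
Conditions: polyphosphoric acid, 90 °C
Reagents that add atoms: none
Why: Intramolecular Friedel–Crafts acylation can only close onto the one free position ortho to the chain, between chain and methoxy group, which gives the 7,8-dioxygenated tetralone.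

Step 3
Reactants: 3 5-bromo-7,8-dimethoxy-3,4-dihydronaphthalen-1(2H)-one
Product: 4 5-bromo-7,8-dihydroxy-3,4-dihydronaphthalen-1(2H)-one
Conditions: BBr3, CH2Cl2, −78 to 0 °C; H2O
Reagents that add atoms: none
Why: Lewis acid-mediated demethylation of aryl methyl ethers by BBr3 leaves the ketone and the aryl bromide untouched.

Step 4
Reactants: 4 5-bromo-7,8-dihydroxy-3,4-dihydronaphthalen-1(2H)-one
Product: 5 7,8-bis(benzyloxy)-5-bromo-3,4-dihydronaphthalen-1(2H)-one
Conditions: BnBr, K2CO3, DMF, 60 °C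
Reagents that add atoms: benzyl bromide, BrCc1ccccc1
Why: Williamson etherification of both phenoxides, with heating so that the hydrogen-bonded C8 phenol is also alkylated, installs protecting groups that the final hydrogenolysis removes.

Step 5
Reactants: 5 7,8-bis(benzyloxy)-5-bromo-3,4-dihydronaphthalen-1(2H)-one
Product: 6 7,8-bis(benzyloxy)-5-iodo-3,4-dihydronaphthalen-1(2H)-one
Conditions: NaI, CuI (cat.), trans-N,N′-dimethylcyclohexane-1,2-diamine (cat.), 1,4-dioxane, 110 °C
Reagents that add atoms: sodium iodide, [Na+].[I-]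
Why: The copper-catalysed aromatic Finkelstein exchange, driven by precipitation of NaBr, turns the aryl bromide into the iodide needed for selective metalation at C5 later.

Step 6
Reactants: 6 7,8-bis(benzyloxy)-5-iodo-3,4-dihydronaphthalen-1(2H)-one
Product: 8 7,8-bis(benzyloxy)-5-iodo-1-methoxy-3,4-dihydronaphthalene, via dimethyl ketal 7 (not isolated)
Conditions: HC(OMe)3, TsOH·H2O (cat.), toluene, 60 to 100 °C (MeOH distilled off); Et3N quench
Reagents that add atoms: trimethyl orthoformate, COC(OC)OC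
Why: Acid-catalysed ketalisation with the orthoformate as water scavenger and thermal loss of methanol from the crowded benzylic ketal should give the conjugated methyl enol ether, C2 being the only carbon that can lose a proton.

Step 7
Reactants: 8 7,8-bis(benzyloxy)-5-iodo-1-methoxy-3,4-dihydronaphthalene
Product: 10 7,8-bis(benzyloxy)-2-bromo-5-iodo-1-methoxy-3,4-dihydronaphthalene, via trans-dibromide 9 (not isolated)
Conditions: Br2 (1 equiv), CH2Cl2, −78 °C; then DBU, −78 °C to rt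
Reagents that add atoms: bromine, BrBr
Why: Bromine addition to the enol ether and base-induced dehydrobromination (addition–elimination) give the β-bromo enol ether, the enol ether being far more nucleophilic than the only arene present at this stage.

Step 8
Reactants: 11 1,3-bis(benzyloxy)-5-bromobenzene
Product: 12 1,5-bis(benzyloxy)-3-bromo-2-iodobenzene
Conditions: NIS, CF3CO2H (cat.), MeCN, 0 °C to rt
Reagents that add atoms: N-iodosuccinimide, O=C1CCC(=O)N1I
Why: Electrophilic aromatic iodination should take the position between bromine and a benzyloxy group, para to the other benzyloxy group, as bromination and formylation of such arenes do.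

Step 9
Reactants: 12 1,5-bis(benzyloxy)-3-bromo-2-iodobenzene; 13 methyl (2R)-oxirane-2-carboxylate
Product: 15 methyl (2R)-3-[2,4-bis(benzyloxy)-6-bromophenyl]-2-hydroxypropanoate, via arylmagnesium chloride 14 (not isolated)
Conditions: i-PrMgCl·LiCl, THF, −40 °C; then CuI (cat.), 13, −40 to −20 °C; aq. NH4Cl
Reagents that add atoms: none
Why: Iodine–magnesium exchange is selective for C–I, and the copper-catalysed aryl Grignard opens the glycidate by SN2 attack at the unsubstituted C3, so the (R) stereocenter of 13 is carried over untouched.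

Step 10
Reactants: 15 methyl (2R)-3-[2,4-bis(benzyloxy)-6-bromophenyl]-2-hydroxypropanoate
Product: 16 methyl (2R)-3-[2,4-bis(benzyloxy)-6-bromophenyl]-2-(triisopropylsilyloxy)propanoate
Conditions: i-Pr3SiOTf, 2,6-lutidine, CH2Cl2, 0 °C to rt
Reagents that add atoms: triisopropylsilyl trifluoromethanesulfonate, CC(C)[Si](C(C)C)(C(C)C)OS(=O)(=O)C(F)(F)F
Why: Silylation of the secondary alcohol with a silyl triflate installs a bulky, non-chelating group that serves Felkin–Anh control in step 15 and is removed later by fluoride.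

Step 11
Reactants: 16 methyl (2R)-3-[2,4-bis(benzyloxy)-6-bromophenyl]-2-(triisopropylsilyloxy)propanoate
Product: 17 (2R)-3-[2,4-bis(benzyloxy)-6-bromophenyl]-N-methoxy-N-methyl-2-(triisopropylsilyloxy)propanamide
Conditions: MeNH(OMe)·HCl, i-PrMgCl, THF, −20 to 0 °C
Reagents that add atoms: N,O-dimethylhydroxylamine hydrochloride, CNOC.Cl
Why: Aminolysis of the ester by the magnesium amide (Weinreb amide formation) proceeds at low temperature without epimerising the α-silyloxy center.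

Step 12
Reactants: 15 methyl (2R)-3-[2,4-bis(benzyloxy)-6-bromophenyl]-2-hydroxypropanoate
Product: 18 methyl (2R)-2-(benzyloxy)-3-[2,4-bis(benzyloxy)-6-bromophenyl]propanoate
Conditions: BnBr, Ag2O, CH2Cl2, rt, dark
Reagents that add atoms: benzyl bromide, BrCc1ccccc1
Why: Silver oxide-mediated O-benzylation (Williamson type, no strong base) protects the α-hydroxy ester without epimerisation and gives the chelating ether needed in step 17.

Step 13
Reactants: 18 methyl (2R)-2-(benzyloxy)-3-[2,4-bis(benzyloxy)-6-bromophenyl]propanoate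
Product: 19 (2R)-2-(benzyloxy)-3-[2,4-bis(benzyloxy)-6-bromophenyl]propanal
Conditions: i-Bu2AlH, CH2Cl2, −78 °C; MeOH, aq. potassium sodium tartrate
Reagents that add atoms: none
Why: Partial hydride reduction of the α-alkoxy ester stops at the chelated aluminium hemiacetal at −78 °C and releases the aldehyde on work-up; it is used at once to protect its stereocenter.

Step 14
Reactants: 10 7,8-bis(benzyloxy)-2-bromo-5-iodo-1-methoxy-3,4-dihydronaphthalene; 17 (2R)-3-[2,4-bis(benzyloxy)-6-bromophenyl]-N-methoxy-N-methyl-2-(triisopropylsilyloxy)propanamide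
Product: 21 (2R)-1-[7,8-bis(benzyloxy)-2-bromo-1-methoxy-3,4-dihydronaphthalen-5-yl]-3-[2,4-bis(benzyloxy)-6-bromophenyl]-2-(triisopropylsilyloxy)propan-1-one, via arylmagnesium chloride 20 (not isolated)
Conditions: i-PrMgCl·LiCl, THF, 0 °C to rt; then 17, 0 °C to rt; aq. NH4Cl
Reagents that add atoms: none
Why: Iodine–magnesium exchange at C5 leaves the vinyl and aryl bromides alone, and the Weinreb ketone synthesis stops at the ketone through the chelated tetrahedral intermediate.

Step 15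
Reactants: 21 (2R)-1-[7,8-bis(benzyloxy)-2-bromo-1-methoxy-3,4-dihydronaphthalen-5-yl]-3-[2,4-bis(benzyloxy)-6-bromophenyl]-2-(triisopropylsilyloxy)propan-1-one
Product: 22 (1R,2R)-1-[7,8-bis(benzyloxy)-2-bromo-1-methoxy-3,4-dihydronaphthalen-5-yl]-3-[2,4-bis(benzyloxy)-6-bromophenyl]-2-(triisopropylsilyloxy)propan-1-ol
Conditions: LiBH(s-Bu)3, THF, −78 °C; H2O
Reagents that add atoms: none
Why: Felkin–Anh (non-chelation) hydride addition of the bulky borohydride anti to the silyloxy group should set the new carbinol center as (R), syn to the existing (R) center.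

Step 16
Reactants: 22 (1R,2R)-1-[7,8-bis(benzyloxy)-2-bromo-1-methoxy-3,4-dihydronaphthalen-5-yl]-3-[2,4-bis(benzyloxy)-6-bromophenyl]-2-(triisopropylsilyloxy)propan-1-ol
Product: 23 7,8-bis(benzyloxy)-2-bromo-1-methoxy-5-(flavan A unit)-3,4-dihydronaphthalene
Conditions: CuI (cat.), 1,10-phenanthroline (cat.), Cs2CO3, toluene, 110 °C
Reagents that add atoms: none
Why: Copper-catalysed intramolecular Ullmann-type C–O coupling of the benzylic alkoxide with the aryl bromide closes the pyran ring without touching either carbinol center, so the syn alcohol gives the 2,3-cis (2R,3R) flavan, the hindered vinyl bromide remaining a spectator.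

Step 17
Reactants: 23 7,8-bis(benzyloxy)-2-bromo-1-methoxy-5-(flavan A unit)-3,4-dihydronaphthalene; 19 (2R)-2-(benzyloxy)-3-[2,4-bis(benzyloxy)-6-bromophenyl]propanal
Product: 26 (1R,2R)-2-(benzyloxy)-3-[2,4-bis(benzyloxy)-6-bromophenyl]-1-[7,8-bis(benzyloxy)-1-methoxy-5-(flavan A unit)-3,4-dihydronaphthalen-2-yl]propan-1-ol, via vinyllithium 24 (not isolated), via vinylmagnesium bromide 25 (not isolated)
Conditions: t-BuLi (2 equiv), Et2O, −78 °C; MgBr2·OEt2; then 19, CH2Cl2, −78 °C; aq. NaHCO3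
Reagents that add atoms: none
Why: Bromine–lithium exchange, transmetalation to magnesium and Cram-chelate-controlled Grignard addition to the α-benzyloxy aldehyde, on the face of the magnesium chelate away from the arylmethyl group, should set the new carbinol center as (R), syn to the benzyloxy center.

Step 18
Reactants: 26 (1R,2R)-2-(benzyloxy)-3-[2,4-bis(benzyloxy)-6-bromophenyl]-1-[7,8-bis(benzyloxy)-1-methoxy-5-(flavan A unit)-3,4-dihydronaphthalen-2-yl]propan-1-ol
Product: 27 7,8-bis(benzyloxy)-1-methoxy-5-(flavan A unit)-2-(flavan B unit)-3,4-dihydronaphthalene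
Conditions: CuI (cat.), 1,10-phenanthroline (cat.), Cs2CO3, toluene, 110 °C; Et3N-treated silica
Reagents that add atoms: none
Why: A second copper-catalysed intramolecular Ullmann-type C–O coupling closes flavan B with retention at both carbinol carbons, under basic conditions that the acid-labile allylic aryl ether and enol ether tolerate.

Step 19
Reactants: 27 7,8-bis(benzyloxy)-1-methoxy-5-(flavan A unit)-2-(flavan B unit)-3,4-dihydronaphthalene
Product: 29 3,4-bis(benzyloxy)-6-bromo-1-(flavan A unit)-7-(flavan B unit)-8,9-dihydro-5H-benzo[7]annulen-5-one, via dibromocyclopropane 28 (not isolated)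
Conditions: CHBr3, KOt-Bu, toluene, −30 °C; pH 7 buffer; then toluene, K2CO3 (solid), 60 °C
Reagents that add atoms: bromoform, BrC(Br)Br
Why: Dibromocarbene, formed from bromoform by α-elimination, adds as an electrophile in a concerted [2+1] cycloaddition to the C1=C2 enol ether bond and gives the 1-methoxy dibromocyclopropane 28. On warming, 28 undergoes the disrotatory cyclopropyl-to-allyl cation opening with departure of the bromide syn to the six-membered ring, helped by the methoxy lone pair and the aryl group, and bromide then takes the methyl group from the oxocarbenium ion. The closest known reaction type is the dihalocarbene ring expansion of cyclic enol ethers and silyl enol ethers to 2-halocycloalk-2-enones. The seven-membered ring arises not by cyclisation but by cleavage of the shared bond of the bicyclo[4.1.0] unit, a one-carbon ring enlargement that leaves the new carbon bonded to C5 and C7. No stereocenter is created, since C5, C6 and C7 are all sp2 in 29 and both cyclopropane diastereomers converge on it. The step needs chemoselectivity for the enol ether over arenes and benzylic C–H bonds, which its nucleophilicity secures, and it needs the alkoxide kept away from the enolisable product, which is secured by making the carbene cold, where 28 should persist, quenching, and only then warming.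

Step 20
Reactants: 29 3,4-bis(benzyloxy)-6-bromo-1-(flavan A unit)-7-(flavan B unit)-8,9-dihydro-5H-benzo[7]annulen-5-one
Product: 32 3,4-bis(benzyloxy)-6-bromo-1-(flavan A unit)-7-(flavan B unit)-5H-benzo[7]annulen-5-one, via potassium dienolate 30 (not isolated), via 6,8-dibromo ketone 31 (not isolated)
Conditions: KN(SiMe3)2, THF, −78 °C; BrCl2C–CCl2Br, −78 °C; then DBU, −78 °C to rt
Reagents that add atoms: none
Why: Kinetic γ-deprotonation at the C8 methylene, bromination of the dienolate by a positive-bromine donor that does not touch arenes, and E2 dehydrobromination give the bromotropone by a halogenation–dehydrohalogenation sequence that spares the flavan C4 methylenes.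

Step 21
Reactants: 32 3,4-bis(benzyloxy)-6-bromo-1-(flavan A unit)-7-(flavan B unit)-5H-benzo[7]annulen-5-one
Product: 33 3,4,6-tris(benzyloxy)-1-(flavan A unit)-7-(flavan B unit)-5H-benzo[7]annulen-5-one
Conditions: NaOBn, BnOH/THF, 0 °C to rt
Reagents that add atoms: sodium benzyloxide, [Na+].[O-]Cc1ccccc1
Why: Addition–elimination of benzyloxide at the bromine-bearing C6 of the 2-bromotropone places the tropolone oxygen, cine substitution being excluded because the other α-carbon is the ring-fusion carbon.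

Step 22
Reactants: 33 3,4,6-tris(benzyloxy)-1-(flavan A unit)-7-(flavan B unit)-5H-benzo[7]annulen-5-one
Product: 34 3,4,6-tris(benzyloxy)-1-[(2R,3R)-5,7-bis(benzyloxy)-3-hydroxychroman-2-yl]-7-(flavan B unit)-5H-benzo[7]annulen-5-one
Conditions: n-Bu4NF, AcOH, THF, rt
Reagents that add atoms: none
Why: Fluoride-mediated desilylation, buffered with acetic acid to protect the benzyloxytropone, frees only the C3 hydroxyl of flavan A.

Step 23
Reactants: 34 3,4,6-tris(benzyloxy)-1-[(2R,3R)-5,7-bis(benzyloxy)-3-hydroxychroman-2-yl]-7-(flavan B unit)-5H-benzo[7]annulen-5-one; 35 3,4,5-tris(benzyloxy)benzoic acid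
Product: 37 (2R,3R)-5,7-bis(benzyloxy)-2-[3,4,6-tris(benzyloxy)-7-(flavan B unit)-5-oxo-5H-benzo[7]annulen-1-yl]chroman-3-yl 3,4,5-tris(benzyloxy)benzoate, via O-acylisourea 36 (not isolated)
Conditions: DCC, DMAP, CH2Cl2, rt
Reagents that add atoms: none
Why: Steglich esterification through the O-acylisourea and the acylpyridinium ion acylates the only free hydroxyl with retention at C3.

Step 24
Reactants: 37 (2R,3R)-5,7-bis(benzyloxy)-2-[3,4,6-tris(benzyloxy)-7-(flavan B unit)-5-oxo-5H-benzo[7]annulen-1-yl]chroman-3-yl 3,4,5-tris(benzyloxy)benzoate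
Product: 38 CNP0217128.1 (flavan A 3-O-gallate of the bis-flavanyl benzotropolone)
Conditions: H2 (1 atm), Pd(OH)2/C, THF/MeOH, rt
Reagents that add atoms: none
Why: Catalytic hydrogenolysis should cleave all eleven benzyl ethers under mild conditions that leave the gallate ester, the benzotropolone and the four stereocenters intact.

Compound list
1 | 4-(3,4-dimethoxyphenyl)butanoic acid | COc1ccc(CCCC(=O)O)cc1OC | starting material
2 | 4-(2-bromo-4,5-dimethoxyphenyl)butanoic acid | COc1cc(Br)c(CCCC(=O)O)cc1OC | intermediate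
3 | 5-bromo-7,8-dimethoxy-3,4-dihydronaphthalen-1(2H)-one | COc1cc(Br)c2CCCC(=O)c2c1OC | intermediate
4 | 5-bromo-7,8-dihydroxy-3,4-dihydronaphthalen-1(2H)-one | Oc1cc(Br)c2CCCC(=O)c2c1O | intermediate
5 | 7,8-bis(benzyloxy)-5-bromo-3,4-dihydronaphthalen-1(2H)-one | O=C1CCCc2c(Br)cc(OCc9ccccc9)c(OCc9ccccc9)c12 | intermediate
6 | 7,8-bis(benzyloxy)-5-iodo-3,4-dihydronaphthalen-1(2H)-one | O=C1CCCc2c(I)cc(OCc9ccccc9)c(OCc9ccccc9)c12 | intermediate
7 | 7,8-bis(benzyloxy)-5-iodo-1,1-dimethoxy-1,2,3,4-tetrahydronaphthalene (not isolated) | COC1(OC)CCCc2c(I)cc(OCc9ccccc9)c(OCc9ccccc9)c12 | intermediate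
8 | 7,8-bis(benzyloxy)-5-iodo-1-methoxy-3,4-dihydronaphthalene | COC1=CCCc2c(I)cc(OCc9ccccc9)c(OCc9ccccc9)c12 | intermediate
9 | 7,8-bis(benzyloxy)-1,2-dibromo-5-iodo-1-methoxy-1,2,3,4-tetrahydronaphthalene (racemic trans adduct, not isolated) | COC1(Br)C(Br)CCc2c(I)cc(OCc9ccccc9)c(OCc9ccccc9)c12 | intermediate
10 | 7,8-bis(benzyloxy)-2-bromo-5-iodo-1-methoxy-3,4-dihydronaphthalene | COC1=C(Br)CCc2c(I)cc(OCc9ccccc9)c(OCc9ccccc9)c12 | intermediate
11 | 1,3-bis(benzyloxy)-5-bromobenzene | Brc1cc(OCc9ccccc9)cc(OCc9ccccc9)c1 | starting material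
12 | 1,5-bis(benzyloxy)-3-bromo-2-iodobenzene | Ic1c(Br)cc(OCc9ccccc9)cc1OCc9ccccc9 | intermediate
13 | methyl (2R)-oxirane-2-carboxylate | COC(=O)[C@H]1CO1 | starting material
14 | [2,4-bis(benzyloxy)-6-bromophenyl]magnesium chloride (not isolated) | Cl[Mg]c1c(Br)cc(OCc9ccccc9)cc1OCc9ccccc9 | intermediate
15 | methyl (2R)-3-[2,4-bis(benzyloxy)-6-bromophenyl]-2-hydroxypropanoate | COC(=O)[C@H](O)Cc1c(Br)cc(OCc9ccccc9)cc1OCc9ccccc9 | intermediate
16 | methyl (2R)-3-[2,4-bis(benzyloxy)-6-bromophenyl]-2-(triisopropylsilyloxy)propanoate | COC(=O)[C@H](O[Si](C(C)C)(C(C)C)C(C)C)Cc1c(Br)cc(OCc9ccccc9)cc1OCc9ccccc9 | intermediate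
17 | (2R)-3-[2,4-bis(benzyloxy)-6-bromophenyl]-N-methoxy-N-methyl-2-(triisopropylsilyloxy)propanamide | CON(C)C(=O)[C@H](O[Si](C(C)C)(C(C)C)C(C)C)Cc1c(Br)cc(OCc9ccccc9)cc1OCc9ccccc9 | intermediate
18 | methyl (2R)-2-(benzyloxy)-3-[2,4-bis(benzyloxy)-6-bromophenyl]propanoate | COC(=O)[C@H](OCc9ccccc9)Cc1c(Br)cc(OCc9ccccc9)cc1OCc9ccccc9 | intermediate
19 | (2R)-2-(benzyloxy)-3-[2,4-bis(benzyloxy)-6-bromophenyl]propanal | O=C[C@H](OCc9ccccc9)Cc1c(Br)cc(OCc9ccccc9)cc1OCc9ccccc9 | intermediate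
20 | [7,8-bis(benzyloxy)-2-bromo-1-methoxy-3,4-dihydronaphthalen-5-yl]magnesium chloride (not isolated) | COC1=C(Br)CCc2c([Mg]Cl)cc(OCc9ccccc9)c(OCc9ccccc9)c12 | intermediate
21 | (2R)-1-[7,8-bis(benzyloxy)-2-bromo-1-methoxy-3,4-dihydronaphthalen-5-yl]-3-[2,4-bis(benzyloxy)-6-bromophenyl]-2-(triisopropylsilyloxy)propan-1-one | COC1=C(Br)CCc2c(C(=O)[C@H](O[Si](C(C)C)(C(C)C)C(C)C)Cc3c(Br)cc(OCc9ccccc9)cc3OCc9ccccc9)cc(OCc9ccccc9)c(OCc9ccccc9)c12 | intermediate
22 | (1R,2R)-1-[7,8-bis(benzyloxy)-2-bromo-1-methoxy-3,4-dihydronaphthalen-5-yl]-3-[2,4-bis(benzyloxy)-6-bromophenyl]-2-(triisopropylsilyloxy)propan-1-ol | COC1=C(Br)CCc2c([C@@H](O)[C@H](O[Si](C(C)C)(C(C)C)C(C)C)Cc3c(Br)cc(OCc9ccccc9)cc3OCc9ccccc9)cc(OCc9ccccc9)c(OCc9ccccc9)c12 | intermediate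
23 | 7,8-bis(benzyloxy)-2-bromo-1-methoxy-5-[(2R,3R)-5,7-bis(benzyloxy)-3-(triisopropylsilyloxy)chroman-2-yl]-3,4-dihydronaphthalene | COC1=C(Br)CCc2c([C@H]3Oc4cc(OCc9ccccc9)cc(OCc9ccccc9)c4C[C@H]3O[Si](C(C)C)(C(C)C)C(C)C)cc(OCc9ccccc9)c(OCc9ccccc9)c12 | intermediate
24 | C2 vinyllithium of 23 (lithium in place of bromine, not isolated) | COC1=C([Li])CCc2c([C@H]3Oc4cc(OCc9ccccc9)cc(OCc9ccccc9)c4C[C@H]3O[Si](C(C)C)(C(C)C)C(C)C)cc(OCc9ccccc9)c(OCc9ccccc9)c12 | intermediate
25 | C2 vinylmagnesium bromide of 23 (not isolated) | COC1=C([Mg]Br)CCc2c([C@H]3Oc4cc(OCc9ccccc9)cc(OCc9ccccc9)c4C[C@H]3O[Si](C(C)C)(C(C)C)C(C)C)cc(OCc9ccccc9)c(OCc9ccccc9)c12 | intermediate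
26 | (1R,2R)-2-(benzyloxy)-3-[2,4-bis(benzyloxy)-6-bromophenyl]-1-[7,8-bis(benzyloxy)-1-methoxy-5-(flavan A unit)-3,4-dihydronaphthalen-2-yl]propan-1-ol | COC1=C([C@@H](O)[C@H](OCc9ccccc9)Cc3c(Br)cc(OCc9ccccc9)cc3OCc9ccccc9)CCc2c([C@H]3Oc4cc(OCc9ccccc9)cc(OCc9ccccc9)c4C[C@H]3O[Si](C(C)C)(C(C)C)C(C)C)cc(OCc9ccccc9)c(OCc9ccccc9)c12 | intermediate
27 | 7,8-bis(benzyloxy)-1-methoxy-5-(flavan A unit)-2-(flavan B unit)-3,4-dihydronaphthalene (key-step precursor) | COC1=C([C@H]3Oc4cc(OCc9ccccc9)cc(OCc9ccccc9)c4C[C@H]3OCc9ccccc9)CCc2c([C@H]3Oc4cc(OCc9ccccc9)cc(OCc9ccccc9)c4C[C@H]3O[Si](C(C)C)(C(C)C)C(C)C)cc(OCc9ccccc9)c(OCc9ccccc9)c12 | intermediate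
28 | dibromocarbene adduct of 27 across C1=C2 (1-methoxy dibromocyclopropane, both cis-fused diastereomers, not isolated) | COC12C(Br)(Br)C1([C@H]3Oc4cc(OCc9ccccc9)cc(OCc9ccccc9)c4C[C@H]3OCc9ccccc9)CCc1c([C@H]3Oc4cc(OCc9ccccc9)cc(OCc9ccccc9)c4C[C@H]3O[Si](C(C)C)(C(C)C)C(C)C)cc(OCc9ccccc9)c(OCc9ccccc9)c12 | intermediate
29 | 3,4-bis(benzyloxy)-6-bromo-1-(flavan A unit)-7-(flavan B unit)-8,9-dihydro-5H-benzo[7]annulen-5-one (key-step product) | O=C1C(Br)=C([C@H]3Oc4cc(OCc9ccccc9)cc(OCc9ccccc9)c4C[C@H]3OCc9ccccc9)CCc2c([C@H]3Oc4cc(OCc9ccccc9)cc(OCc9ccccc9)c4C[C@H]3O[Si](C(C)C)(C(C)C)C(C)C)cc(OCc9ccccc9)c(OCc9ccccc9)c12 | intermediate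
30 | potassium dienolate of 29 (C5 olate, C5=C6 and C7=C8, not isolated) | [K+].[O-]C1=C(Br)C([C@H]3Oc4cc(OCc9ccccc9)cc(OCc9ccccc9)c4C[C@H]3OCc9ccccc9)=CCc2c([C@H]3Oc4cc(OCc9ccccc9)cc(OCc9ccccc9)c4C[C@H]3O[Si](C(C)C)(C(C)C)C(C)C)cc(OCc9ccccc9)c(OCc9ccccc9)c12 | intermediate
31 | 8-bromo derivative of 29 (6,8-dibromo ketone, C8 epimers, not isolated) | O=C1C(Br)=C([C@H]3Oc4cc(OCc9ccccc9)cc(OCc9ccccc9)c4C[C@H]3OCc9ccccc9)C(Br)Cc2c([C@H]3Oc4cc(OCc9ccccc9)cc(OCc9ccccc9)c4C[C@H]3O[Si](C(C)C)(C(C)C)C(C)C)cc(OCc9ccccc9)c(OCc9ccccc9)c12 | intermediate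
32 | 3,4-bis(benzyloxy)-6-bromo-1-(flavan A unit)-7-(flavan B unit)-5H-benzo[7]annulen-5-one (bromotropone) | O=C1C(Br)=C([C@H]3Oc4cc(OCc9ccccc9)cc(OCc9ccccc9)c4C[C@H]3OCc9ccccc9)C=Cc2c([C@H]3Oc4cc(OCc9ccccc9)cc(OCc9ccccc9)c4C[C@H]3O[Si](C(C)C)(C(C)C)C(C)C)cc(OCc9ccccc9)c(OCc9ccccc9)c12 | intermediate
33 | 3,4,6-tris(benzyloxy)-1-(flavan A unit)-7-(flavan B unit)-5H-benzo[7]annulen-5-one | O=C1C(OCc9ccccc9)=C([C@H]3Oc4cc(OCc9ccccc9)cc(OCc9ccccc9)c4C[C@H]3OCc9ccccc9)C=Cc2c([C@H]3Oc4cc(OCc9ccccc9)cc(OCc9ccccc9)c4C[C@H]3O[Si](C(C)C)(C(C)C)C(C)C)cc(OCc9ccccc9)c(OCc9ccccc9)c12 | intermediate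
34 | 3,4,6-tris(benzyloxy)-1-[(2R,3R)-5,7-bis(benzyloxy)-3-hydroxychroman-2-yl]-7-(flavan B unit)-5H-benzo[7]annulen-5-one | O=C1C(OCc9ccccc9)=C([C@H]3Oc4cc(OCc9ccccc9)cc(OCc9ccccc9)c4C[C@H]3OCc9ccccc9)C=Cc2c([C@H]3Oc4cc(OCc9ccccc9)cc(OCc9ccccc9)c4C[C@H]3O)cc(OCc9ccccc9)c(OCc9ccccc9)c12 | intermediate
35 | 3,4,5-tris(benzyloxy)benzoic acid | O=C(O)c1cc(OCc9ccccc9)c(OCc9ccccc9)c(OCc9ccccc9)c1 | starting material
36 | O-acylisourea of 35 and DCC (not isolated) | O=C(OC(=NC1CCCCC1)NC1CCCCC1)c1cc(OCc9ccccc9)c(OCc9ccccc9)c(OCc9ccccc9)c1 | intermediate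
37 | (2R,3R)-5,7-bis(benzyloxy)-2-[3,4,6-tris(benzyloxy)-7-(flavan B unit)-5-oxo-5H-benzo[7]annulen-1-yl]chroman-3-yl 3,4,5-tris(benzyloxy)benzoate | O=C1C(OCc9ccccc9)=C([C@H]3Oc4cc(OCc9ccccc9)cc(OCc9ccccc9)c4C[C@H]3OCc9ccccc9)C=Cc2c([C@H]3Oc4cc(OCc9ccccc9)cc(OCc9ccccc9)c4C[C@H]3OC(=O)c4cc(OCc9ccccc9)c(OCc9ccccc9)c(OCc9ccccc9)c4)cc(OCc9ccccc9)c(OCc9ccccc9)c12 | intermediate
38 | CNP0217128.1: (2R,3R)-5,7-dihydroxy-2-{3,4,6-trihydroxy-5-oxo-7-[(2R,3R)-3,5,7-trihydroxychroman-2-yl]-5H-benzo[7]annulen-1-yl}chroman-3-yl 3,4,5-trihydroxybenzoate | O=C(O[C@@H]1Cc2c(O)cc(O)cc2O[C@@H]1c1cc(O)c(O)c2c(=O)c(O)c([C@H]3Oc4cc(O)cc(O)c4C[C@H]3O)ccc12)c1cc(O)c(O)c(O)c1 | target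

Total step count: 24.
Longest linear sequence: 18 steps (steps 1 to 7, then 14 to 24).

Steps most likely to fail

Step 19. Carbene transfer to the crowded tetrasubstituted C1=C2 bond may be slow, so that the carbene is consumed elsewhere. Alkoxide may also deprotonate the enolisable product at C8 or at C2 of flavan B, leading to carbene capture or β-elimination of benzyloxide. The fallback sets out from 27 and returns at 33; it replaces the one-pot reaction by a stepwise, base-free ring expansion through an isolated cyclopropane. Thermal decarboxylation of Cl3CCO2Na in refluxing 1,2-dimethoxyethane should transfer dichlorocarbene to 27 under neutral conditions and give the more robust 1-methoxy dichlorocyclopropane F1. Heating F1 in xylene over solid K2CO3 at about 130 °C should open it electrocyclically, with loss of chloromethane, to the 6-chloro-8,9-dihydro enone F2. F2 would be dehydrogenated by the protocol of step 20, through the potassium dienolate F3 and the 8-bromo-6-chloro ketone F4, to the 6-chlorotropone F5. NaOBn would then displace chloride from F5 and give 33.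

Step 20. The base may remove the C2–H of flavan B instead of a C8–H, with epimerisation or β-elimination of the C3 benzyloxy group. The dienolate may also brominate at C6 as well as C8, and elimination of the resulting bromides may stall. The fallback sets out from 29 and returns at 32; it replaces halogenation–elimination by oxidation of a silyl dienol ether. Soft enolisation with Me3SiOTf and Et3N in CH2Cl2 at 0 °C should give the trimethylsilyl dienol ether F6. Single-electron oxidation of F6 with 2-iodoxybenzoic acid and 4-methoxypyridine N-oxide in DMSO at room temperature should give 32 under conditions mild enough to leave the flavan C4 methylenes alone.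

Step 17. Chelation control may be incomplete, because ether competes for magnesium and the nucleophile is bulky, giving poor facial selectivity; the basic vinyl-metal may also enolise the α-alkoxy aldehyde. The fallback sets out from 18 and 23 and returns at 26; it replaces the addition by acylation and reagent-controlled reduction. Ester 18 is converted with MeNH(OMe)·HCl and i-PrMgCl into the Weinreb amide F7. Vinyllithium 24, made from 23 as in step 17, is acylated by F7 to the α-benzyloxy enone F8. Corey–Bakshi–Shibata reduction of F8 with BH3·SMe2 and (R)-1-methyl-3,3-diphenyltetrahydro-1H,3H-pyrrolo[1,2-c][1,3,2]oxazaborole, the alkenyl group acting as the larger ketone substituent, should then give the (R)-carbinol 26.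

Further compounds
F1 | step 19 | dichlorocarbene adduct of 27 across C1=C2 (1-methoxy dichlorocyclopropane) | COC12C(Cl)(Cl)C1([C@H]3Oc4cc(OCc9ccccc9)cc(OCc9ccccc9)c4C[C@H]3OCc9ccccc9)CCc1c([C@H]3Oc4cc(OCc9ccccc9)cc(OCc9ccccc9)c4C[C@H]3O[Si](C(C)C)(C(C)C)C(C)C)cc(OCc9ccccc9)c(OCc9ccccc9)c12
F2 | step 19 | 6-chloro analogue of 29 (6-chloro-8,9-dihydro enone) | O=C1C(Cl)=C([C@H]3Oc4cc(OCc9ccccc9)cc(OCc9ccccc9)c4C[C@H]3OCc9ccccc9)CCc2c([C@H]3Oc4cc(OCc9ccccc9)cc(OCc9ccccc9)c4C[C@H]3O[Si](C(C)C)(C(C)C)C(C)C)cc(OCc9ccccc9)c(OCc9ccccc9)c12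
F3 | step 19 | potassium dienolate of F2 | [K+].[O-]C1=C(Cl)C([C@H]3Oc4cc(OCc9ccccc9)cc(OCc9ccccc9)c4C[C@H]3OCc9ccccc9)=CCc2c([C@H]3Oc4cc(OCc9ccccc9)cc(OCc9ccccc9)c4C[C@H]3O[Si](C(C)C)(C(C)C)C(C)C)cc(OCc9ccccc9)c(OCc9ccccc9)c12
F4 | step 19 | 8-bromo derivative of F2 (8-bromo-6-chloro ketone, C8 epimers) | O=C1C(Cl)=C([C@H]3Oc4cc(OCc9ccccc9)cc(OCc9ccccc9)c4C[C@H]3OCc9ccccc9)C(Br)Cc2c([C@H]3Oc4cc(OCc9ccccc9)cc(OCc9ccccc9)c4C[C@H]3O[Si](C(C)C)(C(C)C)C(C)C)cc(OCc9ccccc9)c(OCc9ccccc9)c12
F5 | step 19 | 6-chloro analogue of 32 (chlorotropone) | O=C1C(Cl)=C([C@H]3Oc4cc(OCc9ccccc9)cc(OCc9ccccc9)c4C[C@H]3OCc9ccccc9)C=Cc2c([C@H]3Oc4cc(OCc9ccccc9)cc(OCc9ccccc9)c4C[C@H]3O[Si](C(C)C)(C(C)C)C(C)C)cc(OCc9ccccc9)c(OCc9ccccc9)c12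
F6 | step 20 | trimethylsilyl dienol ether of 29 (C5 silyloxy, C5=C6 and C7=C8) | C[Si](C)(C)OC1=C(Br)C([C@H]3Oc4cc(OCc9ccccc9)cc(OCc9ccccc9)c4C[C@H]3OCc9ccccc9)=CCc2c([C@H]3Oc4cc(OCc9ccccc9)cc(OCc9ccccc9)c4C[C@H]3O[Si](C(C)C)(C(C)C)C(C)C)cc(OCc9ccccc9)c(OCc9ccccc9)c12
F7 | step 17 | (2R)-2-(benzyloxy)-3-[2,4-bis(benzyloxy)-6-bromophenyl]-N-methoxy-N-methylpropanamide | CON(C)C(=O)[C@H](OCc9ccccc9)Cc1c(Br)cc(OCc9ccccc9)cc1OCc9ccccc9
F8 | step 17 | (2R)-2-(benzyloxy)-3-[2,4-bis(benzyloxy)-6-bromophenyl]-1-[7,8-bis(benzyloxy)-1-methoxy-5-(flavan A unit)-3,4-dihydronaphthalen-2-yl]propan-1-one | COC1=C(C(=O)[C@H](OCc9ccccc9)Cc3c(Br)cc(OCc9ccccc9)cc3OCc9ccccc9)CCc2c([C@H]3Oc4cc(OCc9ccccc9)cc(OCc9ccccc9)c4C[C@H]3O[Si](C(C)C)(C(C)C)C(C)C)cc(OCc9ccccc9)c(OCc9ccccc9)c12
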